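**Retrosynthetic overview**
- The C(=O)–CH2 bond of the propanone bridge is made last. The target is read as the addition of the formyl C–H bond of a prenylated phloroglucinaldehyde across the vinyl group of a prenylated styrene, so the aldehyde carbon acts as an acyl-metal nucleophile equivalent (polarity reversal, no protecting groups, no by-product).
- Enabling feature: the phenolic OH groups at C2' and C6' of the phloroglucinol ring, which flank the ring carbon that carries the ketone. Either one binds rhodium as a phenoxide and directs it into the neighbouring formyl C–H bond through a five-membered O,C-chelate.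
- Aldehyde half: one C-prenylation of symmetrical 2,4,6-trihydroxybenzaldehyde. Styrene half: selective 4-O-methylation of 3-bromo-4,5-dihydroxybenzaldehyde, Stille prenylation at C–Br, Wittig methylenation.
- No ring is formed: both benzene rings are bought and only their substituents are set.

Key step: step 5

Remark: the target has no stereocentre and no stereogenic alkene (both prenyl groups end in CMe2), so no stereocontrol is needed. Styrene 8 is polymerisable and is meant to be used directly, cold, with a trace of BHT.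

**Step 1**
Reactants: 1 2,4,6-trihydroxybenzaldehyde; 2 1-bromo-3-methylbut-2-ene (prenyl bromide)
Product: 3 2,4,6-trihydroxy-3-(3-methylbut-2-en-1-yl)benzaldehyde
Conditions: KOH (1.0 equiv), H2O, 2 (1.0 equiv), 0 °C to rt; cold dilute acid work-up
Reagents that add atoms: none
Why: C-alkylation of the ambident phloroglucinolate in water (SN2 at the primary allylic bromide); C3 and C5 of 1 are equivalent, so only one mono-C-prenyl isomer can form, and one equivalent of bromide at low temperature should limit dialkylation.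

**Step 2**
Reactants: 4 3-bromo-4,5-dihydroxybenzaldehyde
Product: 5 3-bromo-5-hydroxy-4-methoxybenzaldehyde
Conditions: MeI (1.05 equiv), Li2CO3 (1.1 equiv), DMF, 45 °C
Reagents that add atoms: iodomethane, CI
Why: Williamson ether synthesis under a weak base; only the most acidic phenol (4-OH, para to the formyl group and ortho to bromine) should be deprotonated, so methylation should stop at the 4-O-methyl ether.

**Step 3**
Reactants: 5 3-bromo-5-hydroxy-4-methoxybenzaldehyde; 6 tributyl(3-methylbut-2-en-1-yl)stannane
Product: 7 3-hydroxy-4-methoxy-5-(3-methylbut-2-en-1-yl)benzaldehyde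
Conditions: Pd(PPh3)4 (5 mol %), 6 (1.5 equiv), DMF, 100 °C, Ar
Reagents that add atoms: none
Why: Stille cross-coupling; reductive elimination at the less hindered allyl terminus should give the linear prenyl arene, and the neutral conditions tolerate the free phenol and the aldehyde.

**Step 4**
Reactants: 7 3-hydroxy-4-methoxy-5-(3-methylbut-2-en-1-yl)benzaldehyde
Product: 8 5-ethenyl-2-methoxy-3-(3-methylbut-2-en-1-yl)phenol
Conditions: Ph3PCH3Br (3 equiv), KOtBu (3 equiv), THF, 0 °C to rt; aq NH4Cl
Reagents that add atoms: methyltriphenylphosphonium bromide, C[P+](c1ccccc1)(c1ccccc1)c1ccccc1.[Br-]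
Why: Wittig methylenation with excess non-stabilised ylide; the phenoxide formed is meta to the formyl group and does not deactivate it by conjugation, and the trisubstituted prenyl alkene is inert.

**Step 5**
Reactants: 3 2,4,6-trihydroxy-3-(3-methylbut-2-en-1-yl)benzaldehyde; 8 5-ethenyl-2-methoxy-3-(3-methylbut-2-en-1-yl)phenol
Product: 9 3,2',4',6'-tetrahydroxy-4-methoxy-3',5-diprenyldihydrochalcone (target)
Conditions: [Rh(cod)Cl]2 (2.5 mol %), (Ra,R,R)-SIPHOS-PE (6 mol %), K3PO4 (10 mol %), 8 (1.5 equiv), 1,4-dioxane, 70 °C, degassed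
Reagents that add atoms: none
Why: The 2-OH (or the equivalent 6-OH) of 3 binds Rh(I) as a phenoxide, the metal inserts into the adjacent formyl C–H bond, and the acyl rhodium hydride is held in a five-membered O,C-chelate; hydride insertion of the vinyl group of 8 and C–C reductive elimination then give the ketone with no by-product. The closest known reaction type is the rhodium/phosphoramidite-catalysed, linear-selective intermolecular hydroacylation of terminal alkenes with unprotected salicylaldehydes. No ring is closed and no stereocentre is formed. The step needs anti-Markovnikov regiochemistry, which the bulky monodentate ligand should secure because branched (benzylic) insertion is reversible and its reductive elimination is slow, whereas the primary alkyl eliminates readily. It needs the vinyl group to react in preference to the two trisubstituted prenyl alkenes, which their far slower insertion should secure. It needs hydroacylation to outrun decarbonylation, which the phenoxide chelate should secure.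

**Compound list**
1 | 2,4,6-trihydroxybenzaldehyde | O=Cc1c(O)cc(O)cc1O | starting material
2 | 1-bromo-3-methylbut-2-ene (prenyl bromide) | CC(C)=CCBr | starting material
3 | 2,4,6-trihydroxy-3-(3-methylbut-2-en-1-yl)benzaldehyde | O=Cc1c(O)cc(O)c(CC=C(C)C)c1O | intermediate
4 | 3-bromo-4,5-dihydroxybenzaldehyde | O=Cc1cc(O)c(O)c(Br)c1 | starting material
5 | 3-bromo-5-hydroxy-4-methoxybenzaldehyde | COc1c(O)cc(C=O)cc1Br | intermediate
6 | tributyl(3-methylbut-2-en-1-yl)stannane | CCCC[Sn](CCCC)(CCCC)CC=C(C)C | starting material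
7 | 3-hydroxy-4-methoxy-5-(3-methylbut-2-en-1-yl)benzaldehyde | COc1c(O)cc(C=O)cc1CC=C(C)C | intermediate
8 | 5-ethenyl-2-methoxy-3-(3-methylbut-2-en-1-yl)phenol | COc1c(O)cc(C=C)cc1CC=C(C)C | intermediate
9 | 3-[3-hydroxy-4-methoxy-5-(3-methylbut-2-en-1-yl)phenyl]-1-[2,4,6-trihydroxy-3-(3-methylbut-2-en-1-yl)phenyl]propan-1-one | COc1c(O)cc(CCC(=O)c2c(O)cc(O)c(CC=C(C)C)c2O)cc1CC=C(C)C | target

**Total step count:** 5
**Longest linear sequence:** 4 steps (steps 2, 3, 4, 5)

**Steps most likely to fail**

Step 5. What may go wrong: Markovnikov (branched) insertion of the vinylarene, or loss of CO from the acyl rhodium hydride, which also deactivates the catalyst as a rhodium carbonyl. Fallback by aldol chemistry, setting out from 7 and returning to the route at 9. Aldehyde 7 would be protected (MOMCl, iPr2NEt, CH2Cl2) as 4-methoxy-3-(methoxymethoxy)-5-(3-methylbut-2-en-1-yl)benzaldehyde F1. Commercial 2,4,6-trihydroxyacetophenone would be C-prenylated with 2 (aq KOH, 0 °C) to 1-[2,4,6-trihydroxy-3-(3-methylbut-2-en-1-yl)phenyl]ethan-1-one F2. This would be protected (NaH, MOMCl, DMF) as 1-[2,4,6-tris(methoxymethoxy)-3-(3-methylbut-2-en-1-yl)phenyl]ethan-1-one F3. Claisen–Schmidt condensation of F3 with F1 (KOH, EtOH/H2O) should give (E)-3-[4-methoxy-3-(methoxymethoxy)-5-(3-methylbut-2-en-1-yl)phenyl]-1-[2,4,6-tris(methoxymethoxy)-3-(3-methylbut-2-en-1-yl)phenyl]prop-2-en-1-one F4. Copper hydride conjugate reduction ([(Ph3P)CuH]6 cat., PhSiH3, toluene), which leaves isolated trisubstituted alkenes alone, should give 3-[4-methoxy-3-(methoxymethoxy)-5-(3-methylbut-2-en-1-yl)phenyl]-1-[2,4,6-tris(methoxymethoxy)-3-(3-methylbut-2-en-1-yl)phenyl]propan-1-one F5. Mild HCl in MeOH at rt would then remove the four MOM groups to give 9.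

Step 1. What may go wrong: over-alkylation to the 3,5-diprenyl compound, O-alkylation, and hydrolysis of the bromide competing with mono-C-alkylation. Fallback by O-alkylation and sigmatropic rearrangement, setting out from 1 and returning at 3. Compound 1 would be converted (MOMCl, iPr2NEt, CH2Cl2; the hydrogen-bonded OH stays free) into 2-hydroxy-4,6-bis(methoxymethoxy)benzaldehyde F6. O-Prenylation with 2 (K2CO3, DMF) should give 2,4-bis(methoxymethoxy)-6-[(3-methylbut-2-en-1-yl)oxy]benzaldehyde F7. Heating in N,N-diethylaniline at about 200 °C (para-Claisen, i.e. Claisen–Cope, rearrangement) should move the prenyl group to the carbon para to that oxygen, giving 6-hydroxy-2,4-bis(methoxymethoxy)-3-(3-methylbut-2-en-1-yl)benzaldehyde F8. HCl in MeOH at rt would then give 3.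

Step 3. What may go wrong: allyl transposition during transmetallation (coupling at the tertiary terminus to give the 1,1-dimethylallyl isomer), or slow oxidative addition into the electron-rich, ortho-substituted bromide. Fallback with reversed polarity (aryl nucleophile, prenyl electrophile), setting out from 5 and returning at 8, so that it also replaces step 4. Compound 5 would be silylated (TBSCl, imidazole, DMF) to 3-bromo-5-[(tert-butyldimethylsilyl)oxy]-4-methoxybenzaldehyde F9. Wittig methylenation (Ph3PCH3Br, KOtBu, THF) should give (3-bromo-5-ethenyl-2-methoxyphenoxy)(tert-butyl)dimethylsilane F10. Bromine–lithium exchange (t-BuLi, 2 equiv, THF, −78 °C) would give {3-[(tert-butyldimethylsilyl)oxy]-5-ethenyl-2-methoxyphenyl}lithium F11. Treatment with CuBr·SMe2 and then 2 (SN2 at the primary carbon) should give tert-butyl[5-ethenyl-2-methoxy-3-(3-methylbut-2-en-1-yl)phenoxy]dimethylsilane F12. TBAF in THF at 0 °C would then give 8.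

**Further compounds**
F1 | step 5 | 4-methoxy-3-(methoxymethoxy)-5-(3-methylbut-2-en-1-yl)benzaldehyde | COCOc1cc(C=O)cc(CC=C(C)C)c1OC
F2 | step 5 | 1-[2,4,6-trihydroxy-3-(3-methylbut-2-en-1-yl)phenyl]ethan-1-one | CC(=O)c1c(O)cc(O)c(CC=C(C)C)c1O
F3 | step 5 | 1-[2,4,6-tris(methoxymethoxy)-3-(3-methylbut-2-en-1-yl)phenyl]ethan-1-one | CC(=O)c1c(OCOC)cc(OCOC)c(CC=C(C)C)c1OCOC
F4 | step 5 | (E)-3-[4-methoxy-3-(methoxymethoxy)-5-(3-methylbut-2-en-1-yl)phenyl]-1-[2,4,6-tris(methoxymethoxy)-3-(3-methylbut-2-en-1-yl)phenyl]prop-2-en-1-one | COCOc1cc(/C=C/C(=O)c2c(OCOC)cc(OCOC)c(CC=C(C)C)c2OCOC)cc(CC=C(C)C)c1OC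
F5 | step 5 | 3-[4-methoxy-3-(methoxymethoxy)-5-(3-methylbut-2-en-1-yl)phenyl]-1-[2,4,6-tris(methoxymethoxy)-3-(3-methylbut-2-en-1-yl)phenyl]propan-1-one | COCOc1cc(CCC(=O)c2c(OCOC)cc(OCOC)c(CC=C(C)C)c2OCOC)cc(CC=C(C)C)c1OC
F6 | step 1 | 2-hydroxy-4,6-bis(methoxymethoxy)benzaldehyde | O=Cc1c(O)cc(OCOC)cc1OCOC
F7 | step 1 | 2,4-bis(methoxymethoxy)-6-[(3-methylbut-2-en-1-yl)oxy]benzaldehyde | O=Cc1c(OCC=C(C)C)cc(OCOC)cc1OCOC
F8 | step 1 | 6-hydroxy-2,4-bis(methoxymethoxy)-3-(3-methylbut-2-en-1-yl)benzaldehyde | O=Cc1c(O)cc(OCOC)c(CC=C(C)C)c1OCOC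
F9 | step 3 | 3-bromo-5-[(tert-butyldimethylsilyl)oxy]-4-methoxybenzaldehyde | COc1c(O[Si](C)(C)C(C)(C)C)cc(C=O)cc1Br
F10 | step 3 | (3-bromo-5-ethenyl-2-methoxyphenoxy)(tert-butyl)dimethylsilane | COc1c(O[Si](C)(C)C(C)(C)C)cc(C=C)cc1Br
F11 | step 3 | {3-[(tert-butyldimethylsilyl)oxy]-5-ethenyl-2-methoxyphenyl}lithium | COc1c(O[Si](C)(C)C(C)(C)C)cc(C=C)cc1[Li]
F12 | step 3 | tert-butyl[5-ethenyl-2-methoxy-3-(3-methylbut-2-en-1-yl)phenoxy]dimethylsilane | COc1c(O[Si](C)(C)C(C)(C)C)cc(C=C)cc1CC=C(C)C
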